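## Retrosynthetic overview
- C7–OAc comes from a late, selective acetylation of the secondary allylic OH. C7–C8 comes from an anti-selective aldol between the α'-enolate of a 2-bromo-4-silyloxy-4-octenylcyclopentenone and methyl (Z)-7-oxohept-5-enoate.
- C10–Br comes from nucleophilic epoxidation of the 4-hydroxy-4-octenylcyclopentenone, then HBr opening and dehydration. This sequence leaves the Z-olefin untouched.
- The C12 carbinol comes from 1,2-propargylation of (R)-4-silyloxycyclopentenone anti to the OSi group, then acetylide alkylation and Lindlar reduction. The directing carbinol is afterwards oxidised to the C9 ketone.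
- (R)-4-Silyloxycyclopentenone comes from meso-cyclopent-4-ene-1,3-diol by lipase desymmetrisation.
- Rings: the single carbocycle is bought, so no ring is built. Only a transient oxirane appears.

Assumption: prostanoid numbering (C1 = ester carbon, C20 = chain end) is used in the comments, and all carbon building blocks are taken as catalogue chemicals.

## Route

Step 1
Reactants: 1 cis-cyclopent-4-ene-1,3-diol (meso)
Product: 2 (1S,4R)-4-hydroxycyclopent-2-en-1-yl acetate
Conditions: lipase (serine hydrolase, EC 3.1.1.3; immobilised Candida antarctica lipase B), vinyl acetate (2 equiv), THF, 25 °C; filter, chromatography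
Reagents that add atoms: vinyl acetate, C=COC(C)=O
Why: This is an enantiotopic-group-selective lipase transesterification (desymmetrisation) in which the enzyme acylates only the (S)-carbinol, the enol leaving group makes it irreversible, and slow over-acylation consumes the minor enantiomer to give ≥98% ee.

Step 2
Reactants: 2 (1S,4R)-4-hydroxycyclopent-2-en-1-yl acetate
Product: 3 (1S,4R)-4-(tert-butyldimethylsilyloxy)cyclopent-2-en-1-yl acetate
Conditions: TBSCl, imidazole, DMF, 0 °C → rt
Reagents that add atoms: TBSCl, CC(C)(C)[Si](C)(C)Cl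
Why: Imidazole-promoted silylation of the free (R)-carbinol touches no stereocentre and marks the oxygen that later directs the 1,2-addition.

Step 3
Reactants: 3 (1S,4R)-4-(tert-butyldimethylsilyloxy)cyclopent-2-en-1-yl acetate
Product: 4 (1S,4R)-4-(tert-butyldimethylsilyloxy)cyclopent-2-en-1-ol
Conditions: K2CO3 (0.2 equiv), MeOH, 0 °C → rt
Reagents that add atoms: none
Why: Base-catalysed transesterification (Zemplén type) removes the acetate under conditions to which the TBS ether and both carbinol centres are inert.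

Step 4
Reactants: 4 (1S,4R)-4-(tert-butyldimethylsilyloxy)cyclopent-2-en-1-ol
Product: 5 (R)-4-(tert-butyldimethylsilyloxy)cyclopent-2-en-1-one
Conditions: activated MnO2, CH2Cl2, rt
Reagents that add atoms: none
Why: Neutral heterogeneous MnO2 oxidation of the allylic alcohol erases the (S)-carbinol, keeps the (R)-OTBS centre and avoids base-induced β-elimination of silanolate.

Step 5
Reactants: 5 (R)-4-(tert-butyldimethylsilyloxy)cyclopent-2-en-1-one; 6 propargyl bromide
Product: 8 (1S,4R)-4-(tert-butyldimethylsilyloxy)-1-(prop-2-yn-1-yl)cyclopent-2-en-1-ol, via allenylzinc bromide 7 (not isolated)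
Conditions: activated Zn dust, 6, THF, 0 °C; then 5, −78 → −20 °C; aq NH4Cl; chromatography
Reagents that add atoms: none
Why: In this Barbier-type propargylation the non-basic allenylzinc adds through a cyclic SE2' transition state (1,2-addition, homopropargyl product) on the enone face anti to OTBS, which sets C12 with OH cis to OTBS, and the minor epimer must be removed here because it would later give the enantiomer.

Step 6
Reactants: 8 (1S,4R)-4-(tert-butyldimethylsilyloxy)-1-(prop-2-yn-1-yl)cyclopent-2-en-1-ol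
Product: 9 (3R,5S)-3-(tert-butyldimethylsilyloxy)-5-(prop-2-yn-1-yl)-5-(triethylsilyloxy)cyclopent-1-ene
Conditions: TESOTf, 2,6-lutidine, CH2Cl2, −78 → 0 °C
Reagents that add atoms: TESOTf, CC[Si](CC)(CC)OS(=O)(=O)C(F)(F)F
Why: Silyl triflate silylation caps the hindered tertiary OH, which prevents O-alkylation and cis-1,3 O→O silyl migration in the strongly basic next step.

Step 7
Reactants: 9 (3R,5S)-3-(tert-butyldimethylsilyloxy)-5-(prop-2-yn-1-yl)-5-(triethylsilyloxy)cyclopent-1-ene; 10 1-iodopentane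
Product: 12 (3R,5S)-3-(tert-butyldimethylsilyloxy)-5-(oct-2-yn-1-yl)-5-(triethylsilyloxy)cyclopent-1-ene, via lithium acetylide 11 (not isolated)
Conditions: n-BuLi (1.05 equiv), THF, −78 °C; DMPU, 10, −78 °C → rt
Reagents that add atoms: none
Why: Acetylide alkylation (SN2 on a primary iodide) builds the C13–C20 chain with unambiguous regiochemistry, and both silyl ethers tolerate n-BuLi.

Step 8
Reactants: 12 (3R,5S)-3-(tert-butyldimethylsilyloxy)-5-(oct-2-yn-1-yl)-5-(triethylsilyloxy)cyclopent-1-ene
Product: 13 (3R,5S)-3-(tert-butyldimethylsilyloxy)-5-[(Z)-oct-2-en-1-yl]-5-(triethylsilyloxy)cyclopent-1-ene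
Conditions: H2 (1 atm), Lindlar catalyst, quinoline, hexane–EtOAc, rt
Reagents that add atoms: none
Why: Lindlar semihydrogenation delivers H2 syn to give the 14Z olefin, the poisoned catalyst leaves the hindered ring olefin alone, and doing it here keeps Pd/H2 away from any C–Br bond or enone.

Step 9
Reactants: 13 (3R,5S)-3-(tert-butyldimethylsilyloxy)-5-[(Z)-oct-2-en-1-yl]-5-(triethylsilyloxy)cyclopent-1-ene
Product: 14 (1S,4R)-1-[(Z)-oct-2-en-1-yl]cyclopent-2-ene-1,4-diol
Conditions: TBAF (3 equiv), THF, 0 °C → rt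
Reagents that add atoms: none
Why: Fluoride-driven desilylation removes both silyl groups without acid, which protects the ionisable tertiary allylic alcohol.

Step 10
Reactants: 14 (1S,4R)-1-[(Z)-oct-2-en-1-yl]cyclopent-2-ene-1,4-diol
Product: 15 (S)-4-hydroxy-4-[(Z)-oct-2-en-1-yl]cyclopent-2-en-1-one
Conditions: activated MnO2, CH2Cl2, rt
Reagents that add atoms: none
Why: Chemoselective MnO2 allylic oxidation can only touch the secondary carbinol, so the relay stereocentre is erased after passing its chirality to C12, and avoiding Cr(VI) rules out Babler–Dauben transposition.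

Step 11
Reactants: 15 (S)-4-hydroxy-4-[(Z)-oct-2-en-1-yl]cyclopent-2-en-1-one
Product: 16 (1S,4S,5R)-4-hydroxy-4-[(Z)-oct-2-en-1-yl]-6-oxabicyclo[3.1.0]hexan-2-one
Conditions: 30% aq H2O2 (3 equiv), NaOH (0.2 equiv), MeOH, −20 → 0 °C, 1 h; Na2S2O3 quench
Reagents that add atoms: hydrogen peroxide, OO
Why: Weitz–Scheffer nucleophilic epoxidation attacks only the electron-poor enone (mainly anti to the octenyl chain, both new centres being erased in step 12), while low temperature and catalytic base suppress retro-aldol racemisation at C12.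

Step 12
Reactants: 16 (1S,4S,5R)-4-hydroxy-4-[(Z)-oct-2-en-1-yl]-6-oxabicyclo[3.1.0]hexan-2-one
Product: 18 (S)-2-bromo-4-hydroxy-4-[(Z)-oct-2-en-1-yl]cyclopent-2-en-1-one, via bromohydrin 17 (not isolated)
Conditions: 48% aq HBr (2 equiv), peroxide-free THF, 0 °C → rt, dark
Reagents that add atoms: hydrogen bromide, Br
Why: Bromide opens the epoxy ketone SN2-fashion at the carbonyl-activated and less hindered Cα, and the β-hydroxyl is then lost through the enol, as in the classical route to 4-halo-Δ4-3-ketosteroids, with no electrophilic bromine present to attack the Z-olefin.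

Step 13
Reactants: 18 (S)-2-bromo-4-hydroxy-4-[(Z)-oct-2-en-1-yl]cyclopent-2-en-1-one
Product: 19 (S)-2-bromo-4-[(Z)-oct-2-en-1-yl]-4-(trimethylsilyloxy)cyclopent-2-en-1-one
Conditions: TMSOTf (1.2 equiv), 2,6-lutidine, CH2Cl2, −78 °C
Reagents that add atoms: TMSOTf, C[Si](C)(C)OS(=O)(=O)C(F)(F)F
Why: Fast low-temperature O-silylation gives the smallest practical protecting group, which removes the acidic OH before enolisation and keeps the oxygen face of C12 sterically open.

Step 14
Reactants: 20 hex-5-ynoic acid; 21 formaldehyde (as paraformaldehyde)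
Product: 23 7-hydroxyhept-5-ynoic acid, via dilithio hexynoate 22 (not isolated)
Conditions: n-BuLi (2.1 equiv), THF–DMPU, −78 → −20 °C; (CH2O)n, −20 °C → rt; 1 M HCl
Reagents that add atoms: none
Why: Acetylide hydroxymethylation works because the carboxylate/acetylide dianion reacts with formaldehyde only at carbon, which installs C7.

Step 15
Reactants: 23 7-hydroxyhept-5-ynoic acid
Product: 24 methyl 7-hydroxyhept-5-ynoate
Conditions: MeOH, cat. H2SO4, rt → 40 °C
Reagents that add atoms: methanol, CO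
Why: Fischer esterification in a large excess of methanol outcompetes self-esterification, and the propargylic alcohol is stable to it.

Step 16
Reactants: 24 methyl 7-hydroxyhept-5-ynoate
Product: 25 methyl (Z)-7-hydroxyhept-5-enoate
Conditions: H2 (1 atm), Lindlar catalyst, quinoline, EtOAc, rt
Reagents that add atoms: none
Why: Lindlar syn-semihydrogenation sets the 5Z geometry, and quinoline stops over-reduction.

Step 17
Reactants: 25 methyl (Z)-7-hydroxyhept-5-enoate
Product: 26 methyl (Z)-7-oxohept-5-enoate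
Conditions: activated MnO2, CH2Cl2, 0 °C; filter through Celite, use at once
Reagents that add atoms: none
Why: MnO2 allylic oxidation runs under neutral heterogeneous conditions with no acid or amine, so the labile Z-enal does not isomerise.

Step 18
Reactants: 19 (S)-2-bromo-4-[(Z)-oct-2-en-1-yl]-4-(trimethylsilyloxy)cyclopent-2-en-1-one; 26 methyl (Z)-7-oxohept-5-enoate
Product: 28 methyl (5Z,7S)-7-{(1R,5S)-3-bromo-5-[(Z)-oct-2-en-1-yl]-2-oxo-5-(trimethylsilyloxy)cyclopent-3-en-1-yl}-7-hydroxyhept-5-enoate, via lithium dienolate 27 (not isolated)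
Conditions: LDA (1.1 equiv), THF, −78 °C, 30 min; 26 (1.3 equiv), −78 °C, 20 min; AcOH/THF quench at −78 °C; chromatography
Reagents that add atoms: none
Why: In this kinetic lithium aldol addition C8 is the only enolisable position, the aldehyde approaches anti to the C12 carbon chain (the larger group and better σ-donor, so syn to the small O–Si oxygen) to give 8R, and the ring-locked E(O)-enolate reacts through a Zimmerman–Traxler chair to give the anti aldol (7S) by 1,2-addition with the 5Z olefin retained.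

Step 19
Reactants: 28 methyl (5Z,7S)-7-{(1R,5S)-3-bromo-5-[(Z)-oct-2-en-1-yl]-2-oxo-5-(trimethylsilyloxy)cyclopent-3-en-1-yl}-7-hydroxyhept-5-enoate
Product: 29 methyl (5Z,7S)-7-{(1R,5S)-3-bromo-5-hydroxy-5-[(Z)-oct-2-en-1-yl]-2-oxocyclopent-3-en-1-yl}-7-hydroxyhept-5-enoate
Conditions: AcOH–THF–H2O (3:1:1), 0 °C → rt
Reagents that add atoms: none
Why: Mild acid-catalysed silyl ether hydrolysis spares the aldol, bromoenone and ester, and any material in which TMS migrated to the C7 oxygen converges on the same diol.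

Step 20
Reactants: 29 methyl (5Z,7S)-7-{(1R,5S)-3-bromo-5-hydroxy-5-[(Z)-oct-2-en-1-yl]-2-oxocyclopent-3-en-1-yl}-7-hydroxyhept-5-enoate
Product: 30 7-acetoxy-7,8-dihydrobromovulone I, methyl (5Z,7S)-7-acetoxy-7-{(1R,5S)-3-bromo-5-hydroxy-5-[(Z)-oct-2-en-1-yl]-2-oxocyclopent-3-en-1-yl}hept-5-enoate
Conditions: Ac2O (2 equiv), pyridine, CH2Cl2, 0 °C, no DMAP; cold dilute citric acid work-up
Reagents that add atoms: acetic anhydride, CC(=O)OC(C)=O
Why: Chemoselective acylation takes only the secondary C7-OH because the tertiary C12-OH is inert without DMAP, C7 keeps its configuration, and weak base at low temperature avoids E1cB loss of acetate to the dienone.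

## Compound list
1 | cis-cyclopent-4-ene-1,3-diol (meso) | O[C@@H]1C=C[C@H](O)C1 | starting material
2 | (1S,4R)-4-hydroxycyclopent-2-en-1-yl acetate | CC(=O)O[C@@H]1C=C[C@H](O)C1 | intermediate
3 | (1S,4R)-4-(tert-butyldimethylsilyloxy)cyclopent-2-en-1-yl acetate | CC(=O)O[C@@H]1C=C[C@H](O[Si](C)(C)C(C)(C)C)C1 | intermediate
4 | (1S,4R)-4-(tert-butyldimethylsilyloxy)cyclopent-2-en-1-ol | O[C@@H]1C=C[C@H](O[Si](C)(C)C(C)(C)C)C1 | intermediate
5 | (R)-4-(tert-butyldimethylsilyloxy)cyclopent-2-en-1-one | O=C1C=C[C@H](O[Si](C)(C)C(C)(C)C)C1 | intermediate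
6 | propargyl bromide | C#CCBr | starting material
7 | allenylzinc bromide | C=C=C[Zn]Br | intermediate
8 | (1S,4R)-4-(tert-butyldimethylsilyloxy)-1-(prop-2-yn-1-yl)cyclopent-2-en-1-ol (OH cis to OTBS) | C#CC[C@@]1(O)C=C[C@H](O[Si](C)(C)C(C)(C)C)C1 | intermediate
9 | (3R,5S)-3-(tert-butyldimethylsilyloxy)-5-(prop-2-yn-1-yl)-5-(triethylsilyloxy)cyclopent-1-ene | C#CC[C@@]1(O[Si](CC)(CC)CC)C=C[C@H](O[Si](C)(C)C(C)(C)C)C1 | intermediate
10 | 1-iodopentane | CCCCCI | starting material
11 | lithium acetylide of 9 | [Li]C#CC[C@@]1(O[Si](CC)(CC)CC)C=C[C@H](O[Si](C)(C)C(C)(C)C)C1 | intermediate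
12 | (3R,5S)-3-(tert-butyldimethylsilyloxy)-5-(oct-2-yn-1-yl)-5-(triethylsilyloxy)cyclopent-1-ene | CCCCCC#CC[C@@]1(O[Si](CC)(CC)CC)C=C[C@H](O[Si](C)(C)C(C)(C)C)C1 | intermediate
13 | (3R,5S)-3-(tert-butyldimethylsilyloxy)-5-[(Z)-oct-2-en-1-yl]-5-(triethylsilyloxy)cyclopent-1-ene | CCCCC/C=C\C[C@@]1(O[Si](CC)(CC)CC)C=C[C@H](O[Si](C)(C)C(C)(C)C)C1 | intermediate
14 | (1S,4R)-1-[(Z)-oct-2-en-1-yl]cyclopent-2-ene-1,4-diol | CCCCC/C=C\C[C@@]1(O)C=C[C@H](O)C1 | intermediate
15 | (S)-4-hydroxy-4-[(Z)-oct-2-en-1-yl]cyclopent-2-en-1-one | CCCCC/C=C\C[C@@]1(O)C=CC(=O)C1 | intermediate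
16 | (1S,4S,5R)-4-hydroxy-4-[(Z)-oct-2-en-1-yl]-6-oxabicyclo[3.1.0]hexan-2-one (oxirane syn to OH, major) | CCCCC/C=C\C[C@@]1(O)[C@@H]2O[C@@H]2C(=O)C1 | intermediate
17 | (2R,3S,4S)-2-bromo-3,4-dihydroxy-4-[(Z)-oct-2-en-1-yl]cyclopentan-1-one | CCCCC/C=C\C[C@@]1(O)[C@H](O)[C@@H](Br)C(=O)C1 | intermediate
18 | (S)-2-bromo-4-hydroxy-4-[(Z)-oct-2-en-1-yl]cyclopent-2-en-1-one | CCCCC/C=C\C[C@@]1(O)C=C(Br)C(=O)C1 | intermediate
19 | (S)-2-bromo-4-[(Z)-oct-2-en-1-yl]-4-(trimethylsilyloxy)cyclopent-2-en-1-one | CCCCC/C=C\C[C@@]1(O[Si](C)(C)C)C=C(Br)C(=O)C1 | intermediate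
20 | hex-5-ynoic acid | C#CCCCC(=O)O | starting material
21 | formaldehyde (used as paraformaldehyde) | C=O | starting material
22 | dilithium salt of hex-5-ynoic acid (carboxylate and acetylide) | [Li]C#CCCCC(=O)O[Li] | intermediate
23 | 7-hydroxyhept-5-ynoic acid | OCC#CCCCC(=O)O | intermediate
24 | methyl 7-hydroxyhept-5-ynoate | COC(=O)CCCC#CCO | intermediate
25 | methyl (Z)-7-hydroxyhept-5-enoate | COC(=O)CCC/C=C\CO | intermediate
26 | methyl (Z)-7-oxohept-5-enoate | COC(=O)CCC/C=C\C=O | intermediate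
27 | lithium cross-conjugated dienolate of 19 (C8=C9–OLi) | CCCCC/C=C\C[C@@]1(O[Si](C)(C)C)C=C(Br)C(O[Li])=C1 | intermediate
28 | methyl (5Z,7S)-7-{(1R,5S)-3-bromo-5-[(Z)-oct-2-en-1-yl]-2-oxo-5-(trimethylsilyloxy)cyclopent-3-en-1-yl}-7-hydroxyhept-5-enoate | CCCCC/C=C\C[C@@]1(O[Si](C)(C)C)C=C(Br)C(=O)[C@@H]1[C@H](/C=C\CCCC(=O)OC)O | intermediate
29 | methyl (5Z,7S)-7-{(1R,5S)-3-bromo-5-hydroxy-5-[(Z)-oct-2-en-1-yl]-2-oxocyclopent-3-en-1-yl}-7-hydroxyhept-5-enoate | CCCCC/C=C\C[C@@]1(O)C=C(Br)C(=O)[C@@H]1[C@H](/C=C\CCCC(=O)OC)O | intermediate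
30 | 7-acetoxy-7,8-dihydrobromovulone I | CCCCC/C=C\C[C@@]1(O)C=C(Br)C(=O)[C@@H]1[C@H](/C=C\CCCC(=O)OC)OC(C)=O | target

## Step count
Total steps: 20. Longest linear sequence: 16 (steps 1–13, then 18–20). Steps 14–17 form the convergent four-step branch.

## Three steps most likely to fail

**Step 18 (aldol).** The risks are modest anti/syn or facial selectivity of the lithium enolate and loss of Z-enal integrity. The fallback sets out from 19 (with 26) and comes back at 28. It replaces the lithium enolate by a boron enolate with a much tighter chair. Soft enolisation of 19 with c-Hex2BCl/Et3N in Et2O (−78 → 0 °C) gives the dicyclohexylboron dienolate F1. At −78 °C this adds 26 to give the anti boron aldolate F2. F2 is cleaved without peroxide (MeOH/pH 7 buffer, then silica gel) to give 28.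

**Step 12 (epoxide to bromoenone).** The risks are incomplete dehydration, acid damage to the tertiary carbinol, and HBr-induced Z/E scrambling. The fallback sets out from 15 and comes back at 19. It masks the side-chain olefin as its dibromide so that the classical Br2/Et3N bromination–dehydrobromination can be used.
- 15 is silylated (TMSOTf, 2,6-lutidine) to the silyloxy enone F3, which blocks bromoetherification.
- Br2 (1.0 equiv, CH2Cl2, −78 °C) adds anti only to the electron-rich olefin to give the threo side-chain dibromide F4.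
- A second equivalent of Br2 at 0 °C gives the tetrabromide F5.
- Et3N removes HBr from the α,β-dibromoketone part to give the tribromide bromoenone F6.
- NaI in acetone, in the dark, performs the stereospecific anti-debromination that regenerates the Z-olefin and gives 19.

**Step 5 (propargylation).** The risks are the allenyl versus propargyl product ratio and the facial ratio. This step also governs the later alkylation in step 7. The fallback sets out from 5 and comes back at 13. It builds the chain by acetate aldol and Wittig olefination instead of alkyne chemistry.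
- LDA/EtOAc gives the lithium enolate of ethyl acetate F7, which adds 1,2 to 5 at −78 °C anti to OTBS to give the β-hydroxy ester F8.
- TESOTf/2,6-lutidine gives the TES ether F9.
- DIBAL-H (toluene, −78 °C) gives the aldehyde F10.
- Hexyltriphenylphosphonium bromide/NaHMDS gives hexylidene(triphenyl)phosphorane F11, which converts F10 under salt-free conditions at −78 °C into the Z-olefin 13.

## Further compounds
F1 | step 18 | dicyclohexylboron dienolate of 19 | CCCCC/C=C\C[C@@]1(O[Si](C)(C)C)C=C(Br)C(OB(C2CCCCC2)C2CCCCC2)=C1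
F2 | step 18 | dicyclohexylboron aldolate of 28 | CCCCC/C=C\C[C@@]1(O[Si](C)(C)C)C=C(Br)C(=O)[C@@H]1[C@H](/C=C\CCCC(=O)OC)OB(C2CCCCC2)C2CCCCC2
F3 | step 12 | (S)-4-[(Z)-oct-2-en-1-yl]-4-(trimethylsilyloxy)cyclopent-2-en-1-one | CCCCC/C=C\C[C@@]1(O[Si](C)(C)C)C=CC(=O)C1
F4 | step 12 | 4-(threo-2,3-dibromooctyl)-4-(trimethylsilyloxy)cyclopent-2-en-1-one (C4 as in 15; 2'R,3'R isomer drawn, 2'S,3'S isomer also formed) | CCCCC[C@@H](Br)[C@H](Br)C[C@@]1(O[Si](C)(C)C)C=CC(=O)C1
F5 | step 12 | trans-2,3-dibromo-4-(threo-2,3-dibromooctyl)-4-(trimethylsilyloxy)cyclopentan-1-one (one diastereomer drawn) | CCCCC[C@@H](Br)[C@H](Br)C[C@@]1(O[Si](C)(C)C)[C@H](Br)[C@@H](Br)C(=O)C1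
F6 | step 12 | 2-bromo-4-(threo-2,3-dibromooctyl)-4-(trimethylsilyloxy)cyclopent-2-en-1-one (2'R,3'R isomer drawn) | CCCCC[C@@H](Br)[C@H](Br)C[C@@]1(O[Si](C)(C)C)C=C(Br)C(=O)C1
F7 | step 5 | lithium enolate of ethyl acetate | C=C(O[Li])OCC
F8 | step 5 | ethyl 2-[(1R,4R)-4-(tert-butyldimethylsilyloxy)-1-hydroxycyclopent-2-en-1-yl]acetate | CCOC(=O)C[C@@]1(O)C=C[C@H](O[Si](C)(C)C(C)(C)C)C1
F9 | step 5 | ethyl 2-[(1R,4R)-4-(tert-butyldimethylsilyloxy)-1-(triethylsilyloxy)cyclopent-2-en-1-yl]acetate | CCOC(=O)C[C@@]1(O[Si](CC)(CC)CC)C=C[C@H](O[Si](C)(C)C(C)(C)C)C1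
F10 | step 5 | 2-[(1R,4R)-4-(tert-butyldimethylsilyloxy)-1-(triethylsilyloxy)cyclopent-2-en-1-yl]acetaldehyde | O=CC[C@@]1(O[Si](CC)(CC)CC)C=C[C@H](O[Si](C)(C)C(C)(C)C)C1
F11 | step 5 | hexylidene(triphenyl)phosphorane | CCCCCC=P(c1ccccc1)(c1ccccc1)c1ccccc1
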